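**Plan**

1. Numbering: chromanone unit O1, C2, C3, C4 with rings A (benzo), B (aryl on C2), C (pyranone); flavan unit O1″, C2″ … C8″ with rings D (benzo) and E (aryl); the furan ring is O7″–C2–C3–C8″–C7″.
2. Retrosynthetic cuts, in order: O7″–C2 (ketal C–O bond of the furan ring); then C3–C4 (enolate C-acylation) and C8″–CH2 (Pd enolate arylation), which separate an 8-bromoflavan, a 4-silyloxyacetophenone and a ring-A benzodioxinone; then O1″–C2″ (Mitsunobu) and C3″–C4″ (aldol) of the flavan.
3. Forward ring order: flavan pyran ring (step 5), ring C as its 2-hydroxy hemiketal (step 10), furan ring last (step 12).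
4. Enabling feature: C2 is a ketal carbon at aryl-ketone oxidation level and C3 is the central CH of a masked 1,3-diketone (C4=O and C2) that also carries ring D with its ortho-phenol O7″. The furan ring is therefore the dehydrative second half of a double ketalization, and H3 stays stereolabile until that ring locks it.
5. Stereochemistry: C2″ from Ru-catalysed asymmetric transfer hydrogenation to the (S)-carbinol followed by Mitsunobu inversion to (2″R). C2 and C3 arise together in step 12: C3 by catalyst-controlled dynamic kinetic selection, C2 from the obligatory cis ring fusion.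
6. Helpers: the hemiketal 2-OH (leaves as water in step 12), benzyl ethers on the flavan (removed in step 11), silyl ethers on rings A and B (removed in step 13).

Key step: step 12

Assumption: 5,7-dihydroxy-2,2-dimethyl-4H-1,3-benzodioxin-4-one (12) is taken as a purchasable building block (otherwise one step from 2,4,6-trihydroxybenzoic acid, acetone and trifluoroacetic anhydride).
Assumption: the sense of induction of the chiral acid in step 12 cannot be predicted with confidence; the acid enantiomer used is the one that favours 18 over the other diastereomer.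

**Route**

Step 1
Reactants: 1 2,4,6-trihydroxybenzaldehyde
Product: 2 2,4-bis(benzyloxy)-6-hydroxybenzaldehyde
Conditions: BnBr (2.05 equiv), K2CO3, DMF, 0 °C to rt
Reagents that add atoms: benzyl bromide, BrCc1ccccc1
Why: Williamson etherification in which the 4-OH and one ortho-OH are alkylated while the remaining ortho-OH, chelated to the formyl group, should stay free.

Step 2
Reactants: 2 2,4-bis(benzyloxy)-6-hydroxybenzaldehyde; 3 1-[4-(benzyloxy)phenyl]ethan-1-one
Product: 4 (E)-3-[2,4-bis(benzyloxy)-6-hydroxyphenyl]-1-[4-(benzyloxy)phenyl]prop-2-en-1-one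
Conditions: KOH, EtOH/THF, rt; then dilute HCl
Reagents that add atoms: none
Why: Claisen–Schmidt (crossed aldol) condensation with E1cB dehydration, which should give the E-enone; no stereocenter is formed.

Step 3
Reactants: 4 (E)-3-[2,4-bis(benzyloxy)-6-hydroxyphenyl]-1-[4-(benzyloxy)phenyl]prop-2-en-1-one
Product: 5 3-[2,4-bis(benzyloxy)-6-hydroxyphenyl]-1-[4-(benzyloxy)phenyl]propan-1-one
Conditions: H2 (1 atm), Pd/C, Ph2S (cat.), EtOAc, rt
Reagents that add atoms: none
Why: Hydrogenation over sulfide-poisoned Pd/C is a known chemoselective alkene reduction that should leave the benzyl ethers and the aryl ketone untouched.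

Step 4
Reactants: 5 3-[2,4-bis(benzyloxy)-6-hydroxyphenyl]-1-[4-(benzyloxy)phenyl]propan-1-one
Product: 6 (1S)-3-[2,4-bis(benzyloxy)-6-hydroxyphenyl]-1-[4-(benzyloxy)phenyl]propan-1-ol
Conditions: RuCl[(S,S)-TsDPEN](p-cymene) (1 mol %), HCO2H/Et3N (5:2), EtOAc, 30 °C
Reagents that add atoms: none
Why: Noyori asymmetric transfer hydrogenation of an aryl alkyl ketone, in which the (S,S)-ligand should deliver hydride in the same sense as for acetophenone and so set the (S)-carbinol centre.

Step 5
Reactants: 6 (1S)-3-[2,4-bis(benzyloxy)-6-hydroxyphenyl]-1-[4-(benzyloxy)phenyl]propan-1-ol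
Product: 7 (2R)-5,7-bis(benzyloxy)-2-[4-(benzyloxy)phenyl]chromane
Conditions: PPh3, DIAD, THF, 0 °C, high dilution
Reagents that add atoms: none
Why: Intramolecular Mitsunobu etherification (6-exo-tet) in which the free phenol displaces the activated carbinol oxygen with inversion, turning (S) into (2R) and closing the flavan pyran ring.

Step 6
Reactants: 7 (2R)-5,7-bis(benzyloxy)-2-[4-(benzyloxy)phenyl]chromane
Product: 8 (2R)-5,7-bis(benzyloxy)-2-[4-(benzyloxy)phenyl]-8-bromochromane
Conditions: NBS (1.0 equiv), CH2Cl2, −40 to 0 °C, dark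
Reagents that add atoms: N-bromosuccinimide, O=C1CCC(=O)N1Br
Why: Electrophilic aromatic bromination, expected at C8 (ortho to O7 and O1, para to O5) as with benzylated flavan-3-ols, the mono-oxygenated ring E being far less reactive.

Step 7
Reactants: 9 1-(4-hydroxyphenyl)ethan-1-one
Product: 10 1-{4-[(triisopropylsilyl)oxy]phenyl}ethan-1-one
Conditions: TIPSCl, imidazole, DMF, rt
Reagents that add atoms: chlorotriisopropylsilane, CC(C)[Si](Cl)(C(C)C)C(C)C
Why: Standard phenol silylation, the bulky triisopropylsilyl ether being chosen so that it should survive the phosphate base of step 8.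

Step 8
Reactants: 8 (2R)-5,7-bis(benzyloxy)-2-[4-(benzyloxy)phenyl]-8-bromochromane; 10 1-{4-[(triisopropylsilyl)oxy]phenyl}ethan-1-one
Product: 11 2-{(2R)-5,7-bis(benzyloxy)-2-[4-(benzyloxy)phenyl]chroman-8-yl}-1-{4-[(triisopropylsilyl)oxy]phenyl}ethan-1-one
Conditions: Pd2(dba)3 (2.5 mol %), XPhos (6 mol %), K3PO4, toluene, 90 °C
Reagents that add atoms: none
Why: Pd-catalysed α-arylation of a methyl ketone enolate (Buchwald–Hartwig type), in which the di-ortho-oxygenated bromide should stop at monoarylation and the C2″ centre is not involved.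

Step 9
Reactants: 12 5,7-dihydroxy-2,2-dimethyl-4H-1,3-benzodioxin-4-one
Product: 13 5,7-bis[(tert-butyldimethylsilyl)oxy]-2,2-dimethyl-4H-1,3-benzodioxin-4-one
Conditions: TBSOTf, 2,6-lutidine, CH2Cl2, 0 °C
Reagents that add atoms: tert-butyldimethylsilyl triflate, CC(C)(C)[Si](C)(C)OS(=O)(=O)C(F)(F)F
Why: Silylation of both phenols, the silyl triflate being used because the 5-OH is hydrogen-bonded to the lactone carbonyl.

Step 10
Reactants: 11 2-{(2R)-5,7-bis(benzyloxy)-2-[4-(benzyloxy)phenyl]chroman-8-yl}-1-{4-[(triisopropylsilyl)oxy]phenyl}ethan-1-one; 13 5,7-bis[(tert-butyldimethylsilyl)oxy]-2,2-dimethyl-4H-1,3-benzodioxin-4-one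
Product: 15 ring-C hemiketal (2-hydroxy-3-arylchroman-4-one form; C2/C3 epimer mixture), via open-chain diketone 14 (not isolated)
Conditions: LiN(SiMe3)2 (2.2 equiv), THF, −78 °C; then 13, −78 to 0 °C; AcOH quench
Reagents that add atoms: none
Why: Claisen-type C-acylation of the lithium enolate by the salicylate acetonide, which expels acetone and frees the ring-A ortho-phenol, and on protonation this phenol should add to the aryl ketone (6-exo-trig) to close ring C as the 2-hydroxy hemiketal, C2 and C3 arising as an equilibrating mixture of epimers.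

Step 11
Reactants: 15 ring-C hemiketal with three benzyl ethers on the flavan unit
Product: 16 ring-C hemiketal with free 5″-, 7″- and 4‴-hydroxyls (C2/C3 epimer mixture)
Conditions: H2 (1 atm), 10 % Pd/C, EtOAc/THF, rt; filtered, concentrated cold, used at once
Reagents that add atoms: none
Why: Neutral hydrogenolysis of the three benzyl aryl ethers, which should spare the silyl ethers, the aryl ketone, the hemiketal and the C2″–O1″ bond, and which frees O7″ only once ring C is in place.

Step 12
Reactants: 16 ring-C hemiketal with free 5″-, 7″- and 4‴-hydroxyls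
Product: 18 (2S,3S,2″R)-ketal carrying silyl ethers on O5 and O7 and on O4′, via oxocarbenium ion 17 (not isolated)
Conditions: TRIP [3,3′-bis(2,4,6-triisopropylphenyl)-1,1′-binaphthyl-2,2′-diyl hydrogen phosphate] (10 mol %; whichever enantiomer gives 18), 4 Å MS, toluene/CH2Cl2, 0.01 M, −20 to 0 °C; stopped at full conversion of 16
Reagents that add atoms: none
Why: Proposed new method: the chiral phosphoric acid should ionise the hemiketal C2–OH of 16 to the aryl-stabilised oxocarbenium ion 17, held as a contact ion pair with the chiral phosphate whose P=O oxygen also hydrogen-bonds the 7″-OH, and this phenol then adds to C2 to close the furan ring by a 5-exo-trig attack on the C2=O1+ bond, the water going to the sieves. The closest known reaction types are the chiral phosphoric acid-catalysed asymmetric spiroketalizations and transacetalizations, which have not been shown for a dehydrative aryl ketalization of a 2-hydroxychroman-4-one. C3 is stereolabile before closure because 16 equilibrates with the open β-diketone and its enol, so the C3 epimers interconvert and the catalyst selects the one that cyclises faster (a dynamic kinetic resolution, needed because the remote C2″ centre gives no useful bias). C2 is then fixed by C3, since the tethered phenol can only reach the face of C2 that gives the cis-fused 6/5 ketal, and after closure H3 can no longer epimerise without breaking a ring. The step needs O-capture to beat loss of H3 from 17 (to the 3-arylflavone) and dehydration to the 3-aroylbenzofuran. This should be secured by the ortho-phenol placed five atoms from C2, by the weak acid at low temperature, and by the silyl ether (not a free hydroxyl) on ring B, which keeps the product ketal from re-ionising.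

Step 13
Reactants: 18 (2S,3S,2″R)-ketal carrying silyl ethers on O5, O7 and O4′
Product: 19 CNP0179743.1
Conditions: TBAF/AcOH (1:1, 4 equiv), THF, 0 °C to rt; Sephadex LH-20
Reagents that add atoms: none
Why: Fluoride cleavage of the three aryl silyl ethers, buffered with acetic acid so that C3 should not be deprotonated and the ketal not opened; no stereocenter is touched.

**Compound list**

1 | 2,4,6-trihydroxybenzaldehyde | O=Cc1c(O)cc(O)cc1O | starting material
2 | 2,4-bis(benzyloxy)-6-hydroxybenzaldehyde | O=Cc1c(O)cc(OCc2ccccc2)cc1OCc1ccccc1 | intermediate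
3 | 1-[4-(benzyloxy)phenyl]ethan-1-one | CC(=O)c1ccc(OCc2ccccc2)cc1 | starting material
4 | (E)-3-[2,4-bis(benzyloxy)-6-hydroxyphenyl]-1-[4-(benzyloxy)phenyl]prop-2-en-1-one | O=C(/C=C/c1c(O)cc(OCc2ccccc2)cc1OCc1ccccc1)c1ccc(OCc2ccccc2)cc1 | intermediate
5 | 3-[2,4-bis(benzyloxy)-6-hydroxyphenyl]-1-[4-(benzyloxy)phenyl]propan-1-one | O=C(CCc1c(O)cc(OCc2ccccc2)cc1OCc1ccccc1)c1ccc(OCc2ccccc2)cc1 | intermediate
6 | (1S)-3-[2,4-bis(benzyloxy)-6-hydroxyphenyl]-1-[4-(benzyloxy)phenyl]propan-1-ol | O[C@@H](CCc1c(O)cc(OCc2ccccc2)cc1OCc1ccccc1)c1ccc(OCc2ccccc2)cc1 | intermediate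
7 | (2R)-5,7-bis(benzyloxy)-2-[4-(benzyloxy)phenyl]chromane | c1ccccc1COc1cc(OCc2ccccc2)c2c(c1)O[C@@H](c1ccc(OCc3ccccc3)cc1)CC2 | intermediate
8 | (2R)-5,7-bis(benzyloxy)-2-[4-(benzyloxy)phenyl]-8-bromochromane | Brc1c(OCc2ccccc2)cc(OCc2ccccc2)c2c1O[C@@H](c1ccc(OCc3ccccc3)cc1)CC2 | intermediate
9 | 1-(4-hydroxyphenyl)ethan-1-one | CC(=O)c1ccc(O)cc1 | starting material
10 | 1-{4-[(triisopropylsilyl)oxy]phenyl}ethan-1-one | CC(=O)c1ccc(O[Si](C(C)C)(C(C)C)C(C)C)cc1 | intermediate
11 | 2-{(2R)-5,7-bis(benzyloxy)-2-[4-(benzyloxy)phenyl]chroman-8-yl}-1-{4-[(triisopropylsilyl)oxy]phenyl}ethan-1-one | O=C(Cc1c(OCc2ccccc2)cc(OCc2ccccc2)c2c1O[C@@H](c1ccc(OCc3ccccc3)cc1)CC2)c1ccc(O[Si](C(C)C)(C(C)C)C(C)C)cc1 | intermediate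
12 | 5,7-dihydroxy-2,2-dimethyl-4H-1,3-benzodioxin-4-one | CC1(C)OC(=O)c2c(O)cc(O)cc2O1 | starting material
13 | 5,7-bis[(tert-butyldimethylsilyl)oxy]-2,2-dimethyl-4H-1,3-benzodioxin-4-one | CC1(C)OC(=O)c2c(O[Si](C)(C)C(C)(C)C)cc(O[Si](C)(C)C(C)(C)C)cc2O1 | intermediate
14 | 2-{(2R)-5,7-bis(benzyloxy)-2-[4-(benzyloxy)phenyl]chroman-8-yl}-1-{2,4-bis[(tert-butyldimethylsilyl)oxy]-6-hydroxyphenyl}-3-{4-[(triisopropylsilyl)oxy]phenyl}propane-1,3-dione (open-chain tautomer) | O=C(c1ccc(O[Si](C(C)C)(C(C)C)C(C)C)cc1)C(C(=O)c1c(O)cc(O[Si](C)(C)C(C)(C)C)cc1O[Si](C)(C)C(C)(C)C)c1c(OCc2ccccc2)cc(OCc2ccccc2)c2c1O[C@@H](c1ccc(OCc3ccccc3)cc1)CC2 | intermediate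
15 | 3-{(2R)-5,7-bis(benzyloxy)-2-[4-(benzyloxy)phenyl]chroman-8-yl}-5,7-bis[(tert-butyldimethylsilyl)oxy]-2-hydroxy-2-{4-[(triisopropylsilyl)oxy]phenyl}chroman-4-one (C2/C3 epimer mixture) | O=C1c2c(O[Si](C)(C)C(C)(C)C)cc(O[Si](C)(C)C(C)(C)C)cc2OC(O)(c2ccc(O[Si](C(C)C)(C(C)C)C(C)C)cc2)C1c1c(OCc2ccccc2)cc(OCc2ccccc2)c2c1O[C@@H](c1ccc(OCc3ccccc3)cc1)CC2 | intermediate
16 | 3-[(2R)-5,7-dihydroxy-2-(4-hydroxyphenyl)chroman-8-yl]-5,7-bis[(tert-butyldimethylsilyl)oxy]-2-hydroxy-2-{4-[(triisopropylsilyl)oxy]phenyl}chroman-4-one (C2/C3 epimer mixture) | O=C1c2c(O[Si](C)(C)C(C)(C)C)cc(O[Si](C)(C)C(C)(C)C)cc2OC(O)(c2ccc(O[Si](C(C)C)(C(C)C)C(C)C)cc2)C1c1c(O)cc(O)c2c1O[C@@H](c1ccc(O)cc1)CC2 | intermediate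
17 | C2 oxocarbenium ion of 16 (4-oxo-3,4-dihydrochromenylium; C3 epimers interconverting) | O=C1c2c(O[Si](C)(C)C(C)(C)C)cc(O[Si](C)(C)C(C)(C)C)cc2[O+]=C(c2ccc(O[Si](C(C)C)(C(C)C)C(C)C)cc2)C1c1c(O)cc(O)c2c1O[C@@H](c1ccc(O)cc1)CC2 | intermediate
18 | (2S,3S,2″R)-ketal: the target with tert-butyldimethylsilyl ethers on O5 and O7 and a triisopropylsilyl ether on O4′ | O=C1c2c(O[Si](C)(C)C(C)(C)C)cc(O[Si](C)(C)C(C)(C)C)cc2O[C@@]2(c3ccc(O[Si](C(C)C)(C(C)C)C(C)C)cc3)Oc3cc(O)c4c(c3[C@@H]12)O[C@@H](c1ccc(O)cc1)CC4 | intermediate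
19 | CNP0179743.1, (2S,3S,2″R) | O=C1c2c(O)cc(O)cc2O[C@@]2(c3ccc(O)cc3)Oc3cc(O)c4c(c3[C@@H]12)O[C@@H](c1ccc(O)cc1)CC4 | target

**Step count and risks**

Total: 13 steps. Longest linear sequence: 11 steps (steps 1–6, 8, 10, 11, 12, 13).

Step 12 is the riskiest. The catalyst may discriminate poorly between the two C3 epimers, or the oxocarbenium ion may lose H3 (elimination to the 3-arylflavone) or open ring C and dehydrate to the aroylbenzofuran. The fallback gives up induction and acid altogether: setting out from 16, the hemiketal hydroxyl is coupled with the 7″-phenol under neutral redox-dehydration conditions (PPh3, DIAD, toluene, 0 °C), the Mitsunobu coupling of a lactol-type hydroxyl with a phenol as used for aryl glycosides. This should give 18 together with the (2R,3R,2″R)-diastereomeric ketal F1. The two are diastereomers and are separated by chromatography, F1 is returned to 16 by mild aqueous acid, and the route is rejoined at 18.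

Step 10 is the second risk. Steric blocking at the enolate carbon, which carries the di-ortho-substituted flavan ring, may lead to O-acylation, recovery of 11, or retro-Claisen cleavage of the crowded diketone. The fallback replaces the Claisen acylation by aldol addition and oxidation. Compound 1 is bis-silylated (TBSCl, imidazole) to 2,4-bis[(tert-butyldimethylsilyl)oxy]-6-hydroxybenzaldehyde F2, whose chelated phenol is benzylated under neutral Mitsunobu conditions (BnOH, PPh3, DIAD) to 2-(benzyloxy)-4,6-bis[(tert-butyldimethylsilyl)oxy]benzaldehyde F3. The lithium enolate of 11 is added to F3 at −78 °C to give the β-hydroxy ketone F4, and Dess–Martin periodinane oxidises this to the open-chain diketone with a benzyl ether on the ring-A ortho oxygen F5. Hydrogenolysis (H2, Pd/C, EtOAc) then removes all four benzyl ethers, the freed ring-A phenol closes ring C, and the route is rejoined at 16.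

Step 13 is the third risk. Fluoride or acetate may enolise C3 and trigger β-elimination of the ring-A phenoxide (ring C opening to the aroylbenzofuran), or the ketal may ionise during work-up. The fallback changes the order of events so that the finished ketal never meets a deprotection. Setting out from 16, the silyl ethers are removed first (TBAF/AcOH, THF, 0 °C), which the hemiketal stage tolerates, to give the fully deprotected hemiketal F6. The furan ring is then closed as the last operation by ordinary mild acid-catalysed ketalization (PPTS, 4 Å MS, EtOAc/acetone, 0 °C). This gives 19 together with its (2R,3R,2″R)-diastereomer F7, which is removed by reversed-phase HPLC; the route is rejoined at 19.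

**Further compounds**

F1 | step 12 | (2R,3R,2″R)-diastereomer of 18 | O=C1c2c(O[Si](C)(C)C(C)(C)C)cc(O[Si](C)(C)C(C)(C)C)cc2O[C@]2(c3ccc(O[Si](C(C)C)(C(C)C)C(C)C)cc3)Oc3cc(O)c4c(c3[C@H]12)O[C@@H](c1ccc(O)cc1)CC4
F2 | step 10 | 2,4-bis[(tert-butyldimethylsilyl)oxy]-6-hydroxybenzaldehyde | O=Cc1c(O)cc(O[Si](C)(C)C(C)(C)C)cc1O[Si](C)(C)C(C)(C)C
F3 | step 10 | 2-(benzyloxy)-4,6-bis[(tert-butyldimethylsilyl)oxy]benzaldehyde | O=Cc1c(OCc2ccccc2)cc(O[Si](C)(C)C(C)(C)C)cc1O[Si](C)(C)C(C)(C)C
F4 | step 10 | 3-{2-(benzyloxy)-4,6-bis[(tert-butyldimethylsilyl)oxy]phenyl}-2-{(2R)-5,7-bis(benzyloxy)-2-[4-(benzyloxy)phenyl]chroman-8-yl}-3-hydroxy-1-{4-[(triisopropylsilyl)oxy]phenyl}propan-1-one (mixture of aldol diastereomers) | OC(c1c(OCc2ccccc2)cc(O[Si](C)(C)C(C)(C)C)cc1O[Si](C)(C)C(C)(C)C)C(C(=O)c1ccc(O[Si](C(C)C)(C(C)C)C(C)C)cc1)c1c(OCc2ccccc2)cc(OCc2ccccc2)c2c1O[C@@H](c1ccc(OCc3ccccc3)cc1)CC2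
F5 | step 10 | 1-{2-(benzyloxy)-4,6-bis[(tert-butyldimethylsilyl)oxy]phenyl}-2-{(2R)-5,7-bis(benzyloxy)-2-[4-(benzyloxy)phenyl]chroman-8-yl}-3-{4-[(triisopropylsilyl)oxy]phenyl}propane-1,3-dione | O=C(c1c(OCc2ccccc2)cc(O[Si](C)(C)C(C)(C)C)cc1O[Si](C)(C)C(C)(C)C)C(C(=O)c1ccc(O[Si](C(C)C)(C(C)C)C(C)C)cc1)c1c(OCc2ccccc2)cc(OCc2ccccc2)c2c1O[C@@H](c1ccc(OCc3ccccc3)cc1)CC2
F6 | step 13 | 3-[(2R)-5,7-dihydroxy-2-(4-hydroxyphenyl)chroman-8-yl]-2,5,7-trihydroxy-2-(4-hydroxyphenyl)chroman-4-one (C2/C3 epimer mixture) | O=C1c2c(O)cc(O)cc2OC(O)(c2ccc(O)cc2)C1c1c(O)cc(O)c2c1O[C@@H](c1ccc(O)cc1)CC2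
F7 | step 13 | (2R,3R,2″R)-diastereomer of 19 | O=C1c2c(O)cc(O)cc2O[C@]2(c3ccc(O)cc3)Oc3cc(O)c4c(c3[C@H]12)O[C@@H](c1ccc(O)cc1)CC4
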